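**Bench note: the flask you take over is zeta**

Early in zeta, at 1.33 h, uncatalysed product reads 10.7% of the substrate charged, and the last reading, at 5.00 h, is 9.0%. Target reads 83.6% there, so 7.40% of the charge is still unread. Theta, with less free catalyst, ends with more uncatalysed product.

| setting | zeta | theta | flask |
|---|---|---|---|
| substrate | 0.020 M | 0.020 M | 0.020 M |
| coupling partner | 0.024 M | 0.024 M | 0.0240 M |
| free catalyst | 26 µM | 17 µM | 26 µM |
| second catalyst | 0.50 mM | 0.50 mM | 0.50 mM |
| remark | the very flask that is asked about, followed so far | run made earlier |  |
| time |  |  | 25 h |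

- zeta (time / h: target / %, uncatalysed product / %): 1.33: 55.6, 10.7; 2.50: 70.4, 11.5; 4.00: 80.5, 9.0; 5.00: 83.6, 9.0
- theta (time / h: target / %, uncatalysed product / %): 2.50: 67.0, 13.6; 5.00: 78.6, 14.1; 8.00: 81.5, 15.6; 10.0: 83.8, 14.4

(readings scatter by 1 percentage point)

- share of target in target plus uncatalysed product at 5.0 min
- share of target in target plus uncatalysed product at 80 min
- share of target in target plus uncatalysed product at 25 h
- which of target and uncatalysed product there is more of at 25 h



Take target over uncatalysed product at a run's last reading and divide by c(free catalyst):

zeta: 0.357 µM⁻¹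

theta: 0.342 µM⁻¹

mean: 0.350 µM⁻¹

I carry this mean as the odds per catalyst, a selectivity factor per unit of free catalyst. The two runs give nearly the same value, so across these two runs the odds go with the free catalyst charge. For your flask at 25 h I reckon:

odds = 0.350 µM⁻¹ × 26 µM = 9.09

share = odds / (1 + odds) = 90.1%

This reckoning speaks to the end of the flask, not to 5.0 min.

The forecast gives 78% at 5.0 min, 84.5% at 80 min and 90% at 25 h, with target ahead. Its ground for the early value: “the instantaneous selectivity at full substrate applies”.

The flask gives 27.2%, 83.1% and 88.9%, with target ahead.

    second catalyst + open intermediate ⇌ catalyst intermediate (K = 8.42 M⁻¹, k = 125 M⁻¹ min⁻¹)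
    substrate + coupling partner → uncatalysed product (k = 0.458 M⁻¹ min⁻¹)
    coupling partner + catalyst intermediate → second catalyst + target (k = 319 M⁻¹ min⁻¹)
    substrate + free catalyst → free catalyst + open intermediate (k = 2990 M⁻¹ min⁻¹)

The forecast parts from the flask at 5.0 min, by 51 percentage points. The flask also holds open intermediate, 17.3% of the substrate charged at 2.50 h, and target draws level with uncatalysed product at 0.216 h. The end share of this flask means odds of 7.97, or 0.307 µM⁻¹ against the carried 0.350 µM⁻¹. In the neighbouring flask with 44.0 µM of free catalyst, the carried value gives odds of 15.4 and a share of 93.9%. That flask ends at 92.8%, with 7.17% uncatalysed product.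

The runs are calculated on assumed constants; the scatter is artificial.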